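**Plan**

1. Numbering (eudesmane): ring A = C1–C5 and C10, ring B = C5–C10, C14 = methyl on C10, C15 = methyl on C4, β = the face of C14. The feature that makes the key step possible: C10 is quaternary and holds a methyl and the two ring-A arms C1–C2 and C5–C4, so ring A written as a 4-alkyl-4-methylcyclohexa-2,5-dienone has two enantiotopic enone arms. C6, the oxygenated ring-B carbon bonded to C5, can be a ketone, which is what an acyl anion leaves behind when it adds to C5.
2. Retrosynthesis: cut the coumarate at its C=C bond and at the O6–acyl bond; take C4–C15 and the C3=C4 bond back to a ring-A Δ1-3-ketone; cut ring B at C5–C6 (aldehyde plus dienone); cut the dienone ring into an α-methyl aldehyde and but-3-en-2-one; cut the chain at C7–C8.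
3. Forward: C7–C8 alkylation builds the chain; Robinson annulation and dehydrogenation give ring A as an achiral dienone; the carbene-catalysed Stetter reaction closes ring B; ring A is then methylated at C4 and deoxygenated at C3 through a regiodefined enol triflate; the p-coumarate is assembled last on O6.
4. Stereochemistry: C10 from the chiral carbene (choice between the two arms); C5 and C7 by equilibration α to the C6 ketone (trans ring fusion, equatorial isopropyl); C6 by hydride attack anti to the C10 methyl; the E olefin from decarboxylative Knoevenagel–Doebner condensation.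

Key step: step 9

Assumption 1: aldehyde 12 is made and cyclised as the racemate at C7, so 13 is a pair of C7 epimers (drawn with C7 undefined) that converge in step 10; other uncontrolled centres that are later erased are likewise drawn undefined.
Assumption 2: the (5aR,10bS) antipode of the triazolium salt is written for step 9; if a pilot run shows the opposite sense of arm selection, the (5aS,10bR) salt is used in the same way.

**Route**

Step 1
Reactants: 1 3-methylbut-3-en-1-ol
Product: 2 4-iodo-2-methylbut-1-ene
Conditions: I2, PPh3, imidazole, CH2Cl2, 0 °C → rt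
Reagents that add atoms: iodine, II
Why: Appel-type iodination, in which the alkoxyphosphonium ion of the primary homoallylic alcohol is displaced by iodide in an SN2 step that leaves the 1,1-disubstituted alkene untouched.

Step 2
Reactants: 3 ethyl 3-methylbutanoate; 2 4-iodo-2-methylbut-1-ene
Product: 4 ethyl 5-methyl-2-(propan-2-yl)hex-5-enoate (racemic)
Conditions: LiN(i-Pr)2, THF, −78 °C; then 2, DMPU, −78 °C → rt
Reagents that add atoms: none
Why: Ester enolate alkylation (SN2) with a primary iodide in the presence of DMPU is standard; the new stereocentre (future C7) forms as the racemate, which is acceptable because C7 is equilibrated later next to the C6 ketone.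

Step 3
Reactants: 4 ethyl 5-methyl-2-(propan-2-yl)hex-5-enoate
Product: 5 ethyl 6-hydroxy-5-methyl-2-(propan-2-yl)hexanoate (diastereomer mixture)
Conditions: 9-borabicyclo[3.3.1]nonane, THF, 0 °C → rt; then 3 M NaOAc aq., 30% H2O2, 0 °C → rt
Reagents that add atoms: hydrogen peroxide, OO
Why: Brown hydroboration–oxidation places boron on the terminal carbon of the 1,1-disubstituted alkene and spares the ester, and buffered peroxide oxidation gives the primary alcohol; the new methyl-bearing stereocentre is uncontrolled and is erased when that carbon becomes the symmetric quaternary centre.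

Step 4
Reactants: 5 ethyl 6-hydroxy-5-methyl-2-(propan-2-yl)hexanoate
Product: 6 ethyl 5-methyl-6-oxo-2-(propan-2-yl)hexanoate (diastereomer mixture)
Conditions: 2,2,6,6-tetramethylpiperidin-1-oxyl (cat.), PhI(OAc)2, CH2Cl2, rt
Reagents that add atoms: none
Why: Nitroxyl-catalysed (oxoammonium) oxidation of a primary alcohol stops at the aldehyde and tolerates the ester.

Step 5
Reactants: 6 ethyl 5-methyl-6-oxo-2-(propan-2-yl)hexanoate; 7 but-3-en-2-one
Product: 9 ethyl 4-(1-methyl-4-oxocyclohex-2-en-1-yl)-2-(propan-2-yl)butanoate (diastereomer mixture), via keto aldehyde Michael adduct 8 (not isolated)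
Conditions: H2SO4 (cat.), toluene, 45 °C then reflux, Dean–Stark
Reagents that add atoms: none
Why: Acid-catalysed Robinson annulation, in which the aldehyde enol adds to the enone (Michael) and the methyl ketone of 8 closes onto the aldehyde by aldol condensation with azeotropic loss of water; the quaternary stereocentre forms without control and disappears in step 6.

Step 6
Reactants: 9 ethyl 4-(1-methyl-4-oxocyclohex-2-en-1-yl)-2-(propan-2-yl)butanoate
Product: 10 ethyl 4-(1-methyl-4-oxocyclohexa-2,5-dien-1-yl)-2-(propan-2-yl)butanoate (racemic)
Conditions: DDQ, 1,4-dioxane, reflux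
Reagents that add atoms: none
Why: DDQ dehydrogenation of a 4,4-disubstituted cyclohex-2-enone is the classical entry to cross-conjugated dienones, the quaternary carbon ruling out aromatisation; the ring becomes symmetric so that only the C7 stereocentre remains.

Step 7
Reactants: 10 ethyl 4-(1-methyl-4-oxocyclohexa-2,5-dien-1-yl)-2-(propan-2-yl)butanoate
Product: 11 4-(4-hydroxy-1-methylcyclohexa-2,5-dien-1-yl)-2-(propan-2-yl)butan-1-ol (diastereomer mixture)
Conditions: i-Bu2AlH (excess), CH2Cl2, −78 → 0 °C; Rochelle salt work-up
Reagents that add atoms: none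
Why: Hydride reduction with i-Bu2AlH takes the ester to the primary alcohol and the dienone carbonyl to the carbinol by 1,2-addition in one operation, because the ester cannot be reduced alone beside the dienone; the carbinol configuration is irrelevant and the acid-sensitive dienol is worked up neutral and used crude.

Step 8
Reactants: 11 4-(4-hydroxy-1-methylcyclohexa-2,5-dien-1-yl)-2-(propan-2-yl)butan-1-ol
Product: 12 4-(1-methyl-4-oxocyclohexa-2,5-dien-1-yl)-2-(propan-2-yl)butanal (racemic at C7)
Conditions: Dess–Martin periodinane, pyridine, CH2Cl2, 0 °C → rt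
Reagents that add atoms: none
Why: Dess–Martin oxidation under pyridine buffering returns the bis-allylic alcohol to the dienone and takes the primary alcohol to the aldehyde without the acid that would trigger dienol–benzene rearrangement.

Step 9
Reactants: 12 4-(1-methyl-4-oxocyclohexa-2,5-dien-1-yl)-2-(propan-2-yl)butanal
Product: 13 cis-fused 15-noreudesm-1-ene-3,6-dione (H-5 β; C10 methyl β; both C7 epimers)
Conditions: (5aR,10bS)-2-(pentafluorophenyl)-5a,10b-dihydro-4H,6H-indeno[2,1-b][1,2,4]triazolo[4,3-d][1,4]oxazin-2-ium tetrafluoroborate (20 mol%), KN(SiMe3)2 (18 mol%), toluene, 23 °C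
Reagents that add atoms: none
Why: Deprotonation of the triazolium salt gives a triazolylidene that adds to the C6 aldehyde; proton transfer forms the Breslow intermediate (an acyl anion equivalent), whose nucleophilic carbon adds 1,4 to C5 of one enone arm, and protonation at C4 followed by collapse of the tetrahedral intermediate releases the C6 ketone and the carbene. The closest known reaction type is the intramolecular Stetter desymmetrisation of 4,4-disubstituted cyclohexa-2,5-dienones carrying a tethered aldehyde under aminoindanol-derived triazolium catalysis, applied here to a six-membered all-carbon closure from an α-branched aliphatic aldehyde, for which the electron-poor N-pentafluorophenyl catalyst is the appropriate choice. Ring B closes in a 6-exo-trig mode through the new C5–C6 bond. C10 becomes stereogenic because the chiral carbene decides which of the two enantiotopic arms (C5 or C1) is attacked, and C5 is fixed relative to C10 by the tether, which can reach the dienone only from the face it occupies, so that H-5 and the C10 methyl end up cis. The selectivity needed is enantiotopic-group selection together with 1,4-addition in preference to benzoin- or aldol-type reactions; the substrate supports this through its non-enolisable dienone, the quaternary C10 that holds the tether over the ring, and the absence of any other electrophile. The C7 configuration is not a concern because both C7 epimers of 13 converge in step 10.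

Step 10
Reactants: 13 cis-fused 15-noreudesm-1-ene-3,6-dione
Product: 14 trans-fused 15-noreudesm-1-ene-3,6-dione (H-5 α; isopropyl at C7 β; C10 methyl β)
Conditions: 1,8-diazabicyclo[5.4.0]undec-7-ene, toluene, 40 °C
Reagents that add atoms: none
Why: Base-mediated epimerisation through the C6 enolates, C5 and C7 both being α to the C6 ketone; the trans-fused isomer with equatorial isopropyl is expected to dominate at equilibrium, as 6-oxo-5α-steroids do over their 5β-epimers, while C10 is untouched.

Step 11
Reactants: 14 trans-fused 15-noreudesm-1-ene-3,6-dione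
Product: 15 15-noreudesm-1-ene-3,6β-diol (H-5 α; isopropyl at C7 β; both C3 epimers)
Conditions: i-Bu2AlH, CH2Cl2, −78 → −20 °C
Reagents that add atoms: none
Why: Hydride reduction with i-Bu2AlH takes the enone to the allylic alcohol by 1,2-addition and attacks the C6 ketone from the α face, because the β (axial) trajectory at C6 is blocked by the syn-axial C10 methyl, so the axial 6β-alcohol results; the C3 configuration is irrelevant.

Step 12
Reactants: 15 15-noreudesm-1-ene-3,6β-diol
Product: 16 6β-hydroxy-15-noreudesm-1-en-3-one
Conditions: MnO2 (activated), CH2Cl2, rt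
Reagents that add atoms: none
Why: Manganese dioxide oxidises allylic alcohols selectively, so the C3 carbinol returns to the enone while the hindered saturated 6β-alcohol is left alone.

Step 13
Reactants: 16 6β-hydroxy-15-noreudesm-1-en-3-one
Product: 17 6β-hydroxyeudesm-1-en-3-one (both C4 epimers)
Conditions: LiN(i-Pr)2 (2.2 equiv), THF, −78 °C; MeI, −78 → −30 °C
Reagents that add atoms: iodomethane, CI
Why: Kinetic α′-deprotonation of the cyclohexenone gives the cross-conjugated lithium dienolate (C4 carries the only acidic C–H bonds because C10 is quaternary), which is C-methylated, the hindered lithium alkoxide at C6 being inert to iodomethane at low temperature; the C4 configuration is irrelevant.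

Step 14
Reactants: 17 6β-hydroxyeudesm-1-en-3-one
Product: 18 6β-hydroxyeudesma-1,3-dien-3-yl trifluoromethanesulfonate
Conditions: LiN(i-Pr)2 (2.2 equiv), THF, −78 → −40 °C; PhNTf2 (1.1 equiv), −78 → 0 °C
Reagents that add atoms: N-phenylbis(trifluoromethanesulfonimide), O=S(=O)(N(c1ccccc1)S(=O)(=O)C(F)(F)F)C(F)(F)F
Why: The same α′-enolisation, now at the C4 methine, gives a single regiodefined dienolate that is O-sulfonylated (enol triflate formation), which fixes the future double bond between C3 and C4.

Step 15
Reactants: 18 6β-hydroxyeudesma-1,3-dien-3-yl trifluoromethanesulfonate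
Product: 19 6β-hydroxyeudesm-3-en-3-yl trifluoromethanesulfonate
Conditions: 2-nitrobenzenesulfonylhydrazide (excess), Et3N, CH2Cl2, rt
Reagents that add atoms: none
Why: Diimide reduction, in which H2 is transferred in a concerted syn fashion to the cis-disubstituted C1=C2 bond, whereas the tetrasubstituted, electron-poor enol triflate double bond is inert to it.

Step 16
Reactants: 19 6β-hydroxyeudesm-3-en-3-yl trifluoromethanesulfonate
Product: 20 eudesm-3-en-6β-ol, (5R,6R,7S,10R)
Conditions: Pd(OAc)2 (cat.), PPh3, n-Bu3N, HCO2H, DMF, 60 °C
Reagents that add atoms: none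
Why: Palladium-catalysed formate reduction of an enol triflate (oxidative addition to zerovalent palladium, decarboxylation of formate to a hydride, reductive elimination) replaces the triflate by hydrogen with the double bond held at C3–C4.

Step 17
Reactants: 20 eudesm-3-en-6β-ol; 21 2,2-dimethyl-1,3-dioxane-4,6-dione (Meldrum's acid)
Product: 22 3-[(eudesm-3-en-6β-yl)oxy]-3-oxopropanoic acid
Conditions: toluene, 100 °C
Reagents that add atoms: none
Why: Alcoholysis of Meldrum's acid with loss of acetone gives malonic acid monoesters even from hindered alcohols (tert-butanol reacts likewise), without acylation catalysts or strong acid that could move the Δ3 bond.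

Step 18
Reactants: 22 3-[(eudesm-3-en-6β-yl)oxy]-3-oxopropanoic acid; 23 4-hydroxybenzaldehyde
Product: 25 eudesm-3-en-6β-yl (2E)-3-(4-hydroxyphenyl)prop-2-enoate (CNP0220414.1), via arylidenemalonate half-ester 24 (not isolated)
Conditions: pyridine, piperidine (cat.), 60 °C
Reagents that add atoms: none
Why: Knoevenagel–Doebner condensation, in which the malonate half-ester condenses with the aldehyde and the adduct 24 loses CO2 in pyridine to give the thermodynamically favoured E-cinnamate, so the phenol needs no protection and the hindered ester bond is not touched.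

**Compound list**

1 | 3-methylbut-3-en-1-ol | C=C(C)CCO | starting material
2 | 4-iodo-2-methylbut-1-ene | C=C(C)CCI | intermediate
3 | ethyl 3-methylbutanoate | CCOC(=O)CC(C)C | starting material
4 | ethyl 5-methyl-2-(propan-2-yl)hex-5-enoate (racemic) | CCOC(=O)C(C(C)C)CCC(C)=C | intermediate
5 | ethyl 6-hydroxy-5-methyl-2-(propan-2-yl)hexanoate (diastereomer mixture) | CCOC(=O)C(C(C)C)CCC(C)CO | intermediate
6 | ethyl 5-methyl-6-oxo-2-(propan-2-yl)hexanoate (diastereomer mixture) | CCOC(=O)C(C(C)C)CCC(C)C=O | intermediate
7 | but-3-en-2-one | CC(=O)C=C | starting material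
8 | ethyl 5-formyl-5-methyl-8-oxo-2-(propan-2-yl)nonanoate (Michael adduct, diastereomer mixture) | CCOC(=O)C(C(C)C)CCC(C)(C=O)CCC(C)=O | intermediate (not isolated)
9 | ethyl 4-(1-methyl-4-oxocyclohex-2-en-1-yl)-2-(propan-2-yl)butanoate (diastereomer mixture) | CCOC(=O)C(C(C)C)CCC1(C)C=CC(=O)CC1 | intermediate
10 | ethyl 4-(1-methyl-4-oxocyclohexa-2,5-dien-1-yl)-2-(propan-2-yl)butanoate (racemic) | CCOC(=O)C(C(C)C)CCC1(C)C=CC(=O)C=C1 | intermediate
11 | 4-(4-hydroxy-1-methylcyclohexa-2,5-dien-1-yl)-2-(propan-2-yl)butan-1-ol (diastereomer mixture) | OCC(C(C)C)CCC1(C)C=CC(O)C=C1 | intermediate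
12 | 4-(1-methyl-4-oxocyclohexa-2,5-dien-1-yl)-2-(propan-2-yl)butanal (racemic at C7; Stetter precursor) | O=CC(C(C)C)CCC1(C)C=CC(=O)C=C1 | intermediate
13 | cis-fused 15-noreudesm-1-ene-3,6-dione (H-5 β, C10 methyl β, both C7 epimers; Stetter product) | O=C1C=C[C@]2(C)CCC(C(C)C)C(=O)[C@@H]2C1 | intermediate
14 | trans-fused 15-noreudesm-1-ene-3,6-dione (H-5 α, 7β-isopropyl, C10 methyl β) | O=C1C=C[C@]2(C)CC[C@@H](C(C)C)C(=O)[C@H]2C1 | intermediate
15 | 15-noreudesm-1-ene-3,6β-diol (H-5 α, 7β-isopropyl, both C3 epimers) | OC1C=C[C@]2(C)CC[C@@H](C(C)C)[C@@H](O)[C@H]2C1 | intermediate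
16 | 6β-hydroxy-15-noreudesm-1-en-3-one (H-5 α, 7β-isopropyl) | O=C1C=C[C@]2(C)CC[C@@H](C(C)C)[C@@H](O)[C@H]2C1 | intermediate
17 | 6β-hydroxyeudesm-1-en-3-one (H-5 α, 7β-isopropyl, both C4 epimers) | CC1C(=O)C=C[C@]2(C)CC[C@@H](C(C)C)[C@@H](O)[C@@H]12 | intermediate
18 | 6β-hydroxyeudesma-1,3-dien-3-yl trifluoromethanesulfonate | CC1=C(OS(=O)(=O)C(F)(F)F)C=C[C@]2(C)CC[C@@H](C(C)C)[C@@H](O)[C@@H]12 | intermediate
19 | 6β-hydroxyeudesm-3-en-3-yl trifluoromethanesulfonate | CC1=C(OS(=O)(=O)C(F)(F)F)CC[C@]2(C)CC[C@@H](C(C)C)[C@@H](O)[C@@H]12 | intermediate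
20 | (5R,6R,7S,10R)-eudesm-3-en-6-ol (eudesm-3-en-6β-ol) | CC1=CCC[C@]2(C)CC[C@@H](C(C)C)[C@@H](O)[C@@H]12 | intermediate
21 | 2,2-dimethyl-1,3-dioxane-4,6-dione (Meldrum's acid) | CC1(C)OC(=O)CC(=O)O1 | starting material
22 | 3-[(eudesm-3-en-6β-yl)oxy]-3-oxopropanoic acid | CC1=CCC[C@]2(C)CC[C@@H](C(C)C)[C@@H](OC(=O)CC(=O)O)[C@@H]12 | intermediate
23 | 4-hydroxybenzaldehyde | O=Cc1ccc(O)cc1 | starting material
24 | 2-[(4-hydroxyphenyl)methylidene]propanedioic acid mono(eudesm-3-en-6β-yl) ester | CC1=CCC[C@]2(C)CC[C@@H](C(C)C)[C@@H](OC(=O)C(=Cc3ccc(O)cc3)C(=O)O)[C@@H]12 | intermediate (not isolated)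
25 | (1R,2S,4aR,8aR)-4a,8-dimethyl-2-(propan-2-yl)-1,2,3,4,4a,5,6,8a-octahydronaphthalen-1-yl (2E)-3-(4-hydroxyphenyl)prop-2-enoate | CC1=CCC[C@]2(C)CC[C@@H](C(C)C)[C@@H](OC(=O)/C=C/c3ccc(O)cc3)[C@@H]12 | target

**Step count and risks**

Total step count: 18. Longest linear sequence: 18 steps (1 → 25); all other components are commercial.

Steps most likely to fail:

Step 9. Carbene addition and Breslow-intermediate formation at the hindered α-branched aldehyde may be too slow for the six-membered closure to compete with base-mediated aldol pathways. Fallback: keep the C5–C6 disconnection but change the acyl-anion equivalent to a nitronate. From 12, condensation with hydroxylamine (NH2OH·HCl, NaOAc, EtOH) would give 4-(1-methyl-4-oxocyclohexa-2,5-dien-1-yl)-2-(propan-2-yl)butanal oxime F1. Oxidation with peroxytrifluoroacetic acid (urea–hydrogen peroxide, trifluoroacetic anhydride, Na2HPO4, MeCN, 0 °C) would give the nitroalkane 4-methyl-4-[4-methyl-3-(nitromethyl)pentyl]cyclohexa-2,5-dien-1-one F2. The bifunctional catalyst 1-[3,5-bis(trifluoromethyl)phenyl]-3-[(1R,2R)-2-(dimethylamino)cyclohexyl]thiourea (or its antipode, as the arm selection requires) would then effect an intramolecular nitro-Michael desymmetrisation of the dienone, again 6-exo-trig and cis-fused for the same geometric reason, to cis-fused 6-nitro-15-noreudesm-1-en-3-one F3. A reductive Nef reaction (aqueous TiCl3, NH4OAc, THF) would convert the secondary nitro group into the C6 ketone, which returns to the route at 13.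

Step 14. The lithium alkoxide at C6 may interfere, either by aggregation that slows enolisation of the hindered C4 methine or by competing O-sulfonylation. Fallback: mask the hydroxyl before enolisation. From 17, 1-(trimethylsilyl)imidazole (CH2Cl2, rt) would give 6β-(trimethylsilyloxy)eudesm-1-en-3-one F4. LiN(i-Pr)2 (1.1 equiv) and PhNTf2 would then give 6β-(trimethylsilyloxy)eudesma-1,3-dien-3-yl trifluoromethanesulfonate F5, and citric acid in methanol at 0 °C would remove the silyl group, which returns to the route at 18.

Step 15. Hydrogen transfer from diimide to the C1=C2 bond, which sits next to the quaternary C10 within a conjugated dienyl triflate, may be too slow or not clean. Fallback: reverse the order of the two reductions and change the hydrogen source. From 18, the palladium-catalysed formate reduction (Pd(OAc)2, PPh3, n-Bu3N, HCO2H, DMF) would first give eudesma-1,3-dien-6β-ol F6. Its cis-disubstituted C1=C2 bond would then be saturated with H2 over RhCl(PPh3)3 (benzene, rt), a catalyst that discriminates strongly against the trisubstituted C3=C4 bond, which returns to the route at 20.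

**Further compounds**

F1 | step 9 | 4-(1-methyl-4-oxocyclohexa-2,5-dien-1-yl)-2-(propan-2-yl)butanal oxime | ON=CC(C(C)C)CCC1(C)C=CC(=O)C=C1
F2 | step 9 | 4-methyl-4-[4-methyl-3-(nitromethyl)pentyl]cyclohexa-2,5-dien-1-one | [O-][N+](=O)CC(C(C)C)CCC1(C)C=CC(=O)C=C1
F3 | step 9 | cis-fused 6-nitro-15-noreudesm-1-en-3-one (H-5 β, C10 methyl β, C6 and C7 epimers) | O=C1C=C[C@]2(C)CCC(C(C)C)C([N+](=O)[O-])[C@@H]2C1
F4 | step 14 | 6β-(trimethylsilyloxy)eudesm-1-en-3-one (both C4 epimers) | CC1C(=O)C=C[C@]2(C)CC[C@@H](C(C)C)[C@@H](O[Si](C)(C)C)[C@@H]12
F5 | step 14 | 6β-(trimethylsilyloxy)eudesma-1,3-dien-3-yl trifluoromethanesulfonate | CC1=C(OS(=O)(=O)C(F)(F)F)C=C[C@]2(C)CC[C@@H](C(C)C)[C@@H](O[Si](C)(C)C)[C@@H]12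
F6 | step 15 | eudesma-1,3-dien-6β-ol | CC1=CC=C[C@]2(C)CC[C@@H](C(C)C)[C@@H](O)[C@@H]12
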